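**Plan**

1. Cuts (side chain numbered C1' at the ring to C32'): the quinone goes back to a 1,4-dimethoxynaphthalene; C15'–C16' (sp2–sp3) to an (E)-vinyl iodide plus a B-alkylborane; C12'–C13' and C15'–CH3 to an allylic bromide, the propargyl dianion and MeI; the ring C–C1' bond to an aryl Grignard reagent plus farnesyl bromide; C16'=C17' to a Wittig methylenation of geranylgeranial.
2. Forward order: menadione → bromoarene → farnesylation (C1'–C12') → oxidation of the (E)-methyl group C12' → bromide → 2-alkyne (C13'–C15' plus CH3) → vinyl iodide; separately geranylgeraniol → C21 diene; the halves are joined at C15'–C16'; the quinone is unmasked last.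
3. Enabling feature: C15' is an sp2 carbon that bears a methyl group and the sp3 carbon C16', while its partner C14' bears H. This is the retron of a methyl alkyne C14'≡C15'–CH3 hydrometalated syn with the metal on C15'. C16'H2–C17'H2 beside C18'=C19' is the retron of the lone CH=CH2 group of a 1,3-diene.
4. Stereochemistry: there are no stereocentres. C2'=C3' and C6'=C7' come from farnesyl bromide; C18'=C19', C22'=C23' and C26'=C27' from geranylgeraniol; C10'=C11' from oxidation of the (E)-methyl group; C14'=C15' from syn-hydrozirconation, retained in iodinolysis and coupling.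
5. Remark: the prenyl building blocks are assumed to be bought as the all-E isomers.

Key step: step 10

**Route**

Step 1
Reactants: 1 menadione (2-methyl-1,4-naphthoquinone)
Product: 3 menadiol dimethyl ether (1,4-dimethoxy-2-methylnaphthalene), via menadiol 2 (not isolated)
Conditions: Na2S2O4, n-Bu4NBr (cat.), THF/H2O, rt; then aq. KOH, Me2SO4, rt
Reagents that add atoms: dimethyl sulfate, COS(=O)(=O)OC
Why: Dithionite reduction to the hydroquinone 2 and double O-methylation of its phenoxide under phase transfer (reductive methylation, Williamson ether synthesis) should mask the base- and nucleophile-sensitive quinone as an arene that tolerates the Grignard, organolithium, zirconium and palladium steps.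

Step 2
Reactants: 3 menadiol dimethyl ether
Product: 4 aryl bromide 2-bromo-1,4-dimethoxy-3-methylnaphthalene
Conditions: Br2, CH2Cl2, 0 °C
Reagents that add atoms: bromine, BrBr
Why: Electrophilic aromatic bromination should occur only at C3, the one free position of the ring activated by both methoxy groups.

Step 3
Reactants: 4 aryl bromide; 5 (2E,6E)-farnesyl bromide
Product: 7 farnesyl arene 2-[(2E,6E)-3,7,11-trimethyldodeca-2,6,10-trien-1-yl]-1,4-dimethoxy-3-methylnaphthalene, via arylmagnesium bromide 6 (not isolated)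
Conditions: Mg, THF, reflux; then 5, THF, 0 °C to rt
Reagents that add atoms: none
Why: Grignard formation and SN2 allylation at the primary allylic carbon of 5 (Grignard–allyl halide coupling) should give 7, because SN2' attack would have to build a quaternary centre and the two E double bonds of 5 take no part.

Step 4
Reactants: 7 farnesyl arene
Product: 8 allylic alcohol (2E,6E,10E)-12-(1,4-dimethoxy-3-methylnaphthalen-2-yl)-2,6,10-trimethyldodeca-2,6,10-trien-1-ol
Conditions: SeO2 (cat.), t-BuOOH, salicylic acid (cat.), CH2Cl2, 0 °C to rt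
Reagents that add atoms: tert-butyl hydroperoxide, CC(C)(C)OO
Why: SeO2-catalysed allylic oxidation (Riley oxidation; ene reaction then [2,3]-sigmatropic shift) should favour the least hindered, terminal isopropylidene group and hydroxylate its (E)-methyl group, which makes the terminal alkene the E-configured C10'=C11' double bond.

Step 5
Reactants: 8 allylic alcohol
Product: 9 allylic bromide 2-[(2E,6E,10E)-12-bromo-3,7,11-trimethyldodeca-2,6,10-trien-1-yl]-1,4-dimethoxy-3-methylnaphthalene
Conditions: CBr4, PPh3, CH2Cl2, 0 °C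
Reagents that add atoms: tetrabromomethane, BrC(Br)(Br)Br
Why: The Appel reaction should convert the primary allylic alcohol into the bromide under neutral conditions, without allylic transposition or loss of the 10E geometry.

Step 6
Reactants: 9 allylic bromide
Product: 11 methyl alkyne 2-[(2E,6E,10E)-3,7,11-trimethylhexadeca-2,6,10-trien-14-yn-1-yl]-1,4-dimethoxy-3-methylnaphthalene, via lithium acetylide 10 (not isolated)
Conditions: allene, n-BuLi (2 equiv), THF/Et2O, −78 to −15 °C; then 9, −78 °C to rt; then MeI, 0 °C to rt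
Reagents that add atoms: allene (propadiene), C=C=C; iodomethane, CI
Why: In this propargylation of an allylic halide, 1,3-dilithiopropyne should displace the primary bromide by SN2 attack through its sp3 carbon to give acetylide 10, which MeI then C-methylates, so that C13', C14', C15' and the C15' methyl group arrive in one flask.

Step 7
Reactants: 11 methyl alkyne
Product: 13 vinyl iodide 2-[(2E,6E,10E,14E)-15-iodo-3,7,11-trimethylhexadeca-2,6,10,14-tetraen-1-yl]-1,4-dimethoxy-3-methylnaphthalene, via alkenylzirconocene chloride 12 (not isolated)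
Conditions: Cp2Zr(H)Cl (2.2 equiv), THF, 50 °C; then I2, THF, 0 °C
Reagents that add atoms: iodine, II
Why: In this hydrozirconation–iodination, syn addition of H–Zr under equilibrating conditions should place zirconium on the less hindered, methyl-bearing carbon C15' cis to the new C14'–H, and iodinolysis of the C–Zr bond with retention should give the 14E vinyl iodide, while trisubstituted alkenes react far more slowly with Cp2Zr(H)Cl.

Step 8
Reactants: 14 (2E,6E,10E)-geranylgeraniol
Product: 15 (2E,6E,10E)-geranylgeranial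
Conditions: MnO2, CH2Cl2, rt
Reagents that add atoms: none
Why: MnO2 oxidises allylic alcohols chemoselectively and should give the enal without isomerising the C2=C3 double bond or touching the isolated alkenes.

Step 9
Reactants: 15 (2E,6E,10E)-geranylgeranial
Product: 16 pentaene (3E,7E,11E)-4,8,12,16-tetramethylheptadeca-1,3,7,11,15-pentaene
Conditions: Ph3PCH3Br, KOt-Bu, THF, 0 °C to rt
Reagents that add atoms: methyltriphenylphosphonium bromide, C[P+](c1ccccc1)(c1ccccc1)c1ccccc1.[Br-]
Why: Wittig methylenation with the non-stabilised ylide adds the carbon that becomes C16' and creates no stereogenic alkene, while the conjugated 3E double bond is untouched.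

Step 10
Reactants: 16 pentaene; 13 vinyl iodide
Product: 18 menaquinone-8 hydroquinone dimethyl ether 2-[(2E,6E,10E,14E,18E,22E,26E)-3,7,11,15,19,23,27,31-octamethyldotriaconta-2,6,10,14,18,22,26,30-octaen-1-yl]-1,4-dimethoxy-3-methylnaphthalene, via B-alkyl-9-borabicyclononane 17 (not isolated)
Conditions: 9-BBN-H (1.1 equiv), THF, 0 °C to rt; then 13, Pd(dppf)Cl2 (5 mol %), AsPh3, Cs2CO3, DMF/THF/H2O, rt
Reagents that add atoms: none
Why: 9-BBN-H adds syn and anti-Markovnikov to C16'=C17' of 16, the only monosubstituted double bond, to give the homoallylic borane 17; zerovalent palladium formed in situ from Pd(dppf)Cl2 then inserts into the C15'–I bond of 13, takes the primary alkyl group from the base-activated borane by transmetalation and forms the sp2–sp3 C15'–C16' bond by reductive elimination. The closest known reaction type is the B-alkyl Suzuki–Miyaura coupling of a B-alkyl-9-BBN with a trisubstituted (E)-2-iodo-2-alkene. No ring is closed and no stereocentre is created; the one stereochemical element at stake, the C14'=C15' geometry, is controlled by the vinyl iodide, whose configuration is retained in oxidative addition and reductive elimination, so the 14E alkene should result. The step needs hydroboration of one alkene out of five, which the bulk of 9-BBN-H and the single CH=CH2 terminus of the diene should secure, with boron on the terminal carbon for steric reasons. It also needs reductive elimination to outrun β-hydride elimination of the homoallylic alkylpalladium intermediate, which the wide bite angle of dppf and the AsPh3 additive should secure. The dimethoxynaphthalene and the other trisubstituted alkenes should be inert to 9-BBN-H at rt and to the mild aqueous Cs2CO3 medium.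

Step 11
Reactants: 18 menaquinone-8 hydroquinone dimethyl ether
Product: 19 menaquinone-8
Conditions: (NH4)2Ce(NO3)6, MeCN/CH2Cl2/H2O, 0 °C
Reagents that add atoms: water, O
Why: Oxidative demethylation of the 1,4-dimethoxyarene by tetravalent cerium (two one-electron oxidations, attack of water at the ipso carbons, loss of two molecules of methanol) should give the quinone at 0 °C without attack on the isolated trisubstituted alkenes.

**Compound list**

1 | menadione (2-methyl-1,4-naphthoquinone) | CC1=CC(=O)c2ccccc2C1=O | starting material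
2 | menadiol (2-methylnaphthalene-1,4-diol) | Cc1cc(O)c2ccccc2c1O | intermediate
3 | menadiol dimethyl ether (1,4-dimethoxy-2-methylnaphthalene) | COc1cc(C)c(OC)c2ccccc12 | intermediate
4 | 2-bromo-1,4-dimethoxy-3-methylnaphthalene | COc1c(Br)c(C)c(OC)c2ccccc12 | intermediate
5 | (2E,6E)-farnesyl bromide | CC(C)=CCC/C(C)=C/CC/C(C)=C/CBr | starting material
6 | (1,4-dimethoxy-3-methylnaphthalen-2-yl)magnesium bromide | COc1c([Mg]Br)c(C)c(OC)c2ccccc12 | intermediate
7 | 2-[(2E,6E)-3,7,11-trimethyldodeca-2,6,10-trien-1-yl]-1,4-dimethoxy-3-methylnaphthalene | COc1c(C)c(C/C=C(\C)CC/C=C(\C)CCC=C(C)C)c(OC)c2ccccc12 | intermediate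
8 | (2E,6E,10E)-12-(1,4-dimethoxy-3-methylnaphthalen-2-yl)-2,6,10-trimethyldodeca-2,6,10-trien-1-ol | COc1c(C)c(C/C=C(\C)CC/C=C(\C)CC/C=C(\C)CO)c(OC)c2ccccc12 | intermediate
9 | 2-[(2E,6E,10E)-12-bromo-3,7,11-trimethyldodeca-2,6,10-trien-1-yl]-1,4-dimethoxy-3-methylnaphthalene | COc1c(C)c(C/C=C(\C)CC/C=C(\C)CC/C=C(\C)CBr)c(OC)c2ccccc12 | intermediate
10 | lithium acetylide of the terminal alkyne (lithium on C15') | COc1c(C)c(C/C=C(\C)CC/C=C(\C)CC/C=C(\C)CCC#C[Li])c(OC)c2ccccc12 | intermediate
11 | 2-[(2E,6E,10E)-3,7,11-trimethylhexadeca-2,6,10-trien-14-yn-1-yl]-1,4-dimethoxy-3-methylnaphthalene | COc1c(C)c(C/C=C(\C)CC/C=C(\C)CC/C=C(\C)CCC#CC)c(OC)c2ccccc12 | intermediate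
12 | alkenylzirconocene chloride, Cp2ZrCl on C15' cis to H on C14' (cyclopentadienyl rings drawn σ-bound in the SMILES) | COc1c(C)c(C/C=C(\C)CC/C=C(\C)CC/C=C(\C)CC/C=C(\C)[Zr](Cl)(C3C=CC=C3)C3C=CC=C3)c(OC)c2ccccc12 | intermediate
13 | 2-[(2E,6E,10E,14E)-15-iodo-3,7,11-trimethylhexadeca-2,6,10,14-tetraen-1-yl]-1,4-dimethoxy-3-methylnaphthalene | COc1c(C)c(C/C=C(\C)CC/C=C(\C)CC/C=C(\C)CC/C=C(\C)I)c(OC)c2ccccc12 | intermediate
14 | (2E,6E,10E)-geranylgeraniol | CC(C)=CCC/C(C)=C/CC/C(C)=C/CC/C(C)=C/CO | starting material
15 | (2E,6E,10E)-geranylgeranial | CC(C)=CCC/C(C)=C/CC/C(C)=C/CC/C(C)=C/C=O | intermediate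
16 | (3E,7E,11E)-4,8,12,16-tetramethylheptadeca-1,3,7,11,15-pentaene | CC(C)=CCC/C(C)=C/CC/C(C)=C/CC/C(C)=C/C=C | intermediate
17 | 9-[(3E,7E,11E)-4,8,12,16-tetramethylheptadeca-3,7,11,15-tetraen-1-yl]-9-borabicyclo[3.3.1]nonane | CC(C)=CCC/C(C)=C/CC/C(C)=C/CC/C(C)=C/CCB1C2CCCC1CCC2 | intermediate
18 | menaquinone-8 hydroquinone dimethyl ether, 2-[(2E,6E,10E,14E,18E,22E,26E)-3,7,11,15,19,23,27,31-octamethyldotriaconta-2,6,10,14,18,22,26,30-octaen-1-yl]-1,4-dimethoxy-3-methylnaphthalene | COc1c(C)c(C/C=C(\C)CC/C=C(\C)CC/C=C(\C)CC/C=C(\C)CC/C=C(\C)CC/C=C(\C)CC/C=C(\C)CCC=C(C)C)c(OC)c2ccccc12 | intermediate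
19 | menaquinone-8 | CC(C)=CCC/C(C)=C/CC/C(C)=C/CC/C(C)=C/CC/C(C)=C/CC/C(C)=C/CC/C(C)=C/CC/C(C)=C/CC1=C(C)C(=O)c2ccccc2C1=O | target

**Step count and risks**

Total steps: 11. Longest linear sequence: 9 steps (steps 1 to 7, 10 and 11, from 1); steps 8 and 9 make the left half.

Steps most likely to fail:

Step 4 (poor site selectivity among three trisubstituted alkenes, and over-oxidation to the enal). The fallback sets out from 7 and comes back at 8. Terminal-selective bromohydrin formation (NBS, THF/H2O, 0 °C) should give the terminal bromohydrin F1. K2CO3 in MeOH should then give the terminal epoxide F2, and H5IO6 in THF/Et2O the trisnor aldehyde F3 with loss of acetone. A Wittig reaction with Ph3P=C(CH3)CO2Et (CH2Cl2, rt) should give the (E)-enoate F4, and reduction with i-Bu2AlH (CH2Cl2, −78 °C) should give 8.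

Step 7 (zirconium placed on the wrong alkyne carbon, or hydrozirconation of trisubstituted alkenes during equilibration). The fallback sets out from 9 and comes back at 13. Alkylation of 9 with 3-lithio-1-(trimethylsilyl)propyne (from 1-(trimethylsilyl)propyne and n-BuLi, THF, −78 °C) should give the silyl alkyne F5. Hydroalumination with i-Bu2AlH in hexane at 50 °C (aluminium geminal to silicon, net anti addition), then MeLi and MeI, should give the (E)-vinylsilane F6; here silicon fixes the regiochemistry. Iododesilylation with N-iodosuccinimide in (CF3)2CHOH at 0 °C should give 13 with retention.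

Step 10 (hydroboration of more than one alkene, or protodeboronation and β-hydride elimination instead of coupling). The fallback sets out from 16 and comes back at 18. Hydroboration with bis(1,2-dimethylpropyl)borane and oxidation (NaOH, H2O2) should give homogeranylgeraniol F7, which can be purified. I2, PPh3 and imidazole should give homogeranylgeranyl iodide F8. Iodine–lithium exchange with t-BuLi (Et2O, −78 °C) and transmetalation with ZnBr2 should give homogeranylgeranylzinc bromide F9, which is joined to 13 by Negishi coupling (Pd(dppf)Cl2 cat., THF, rt) to give 18.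

**Further compounds**

F1 | step 4 | terminal bromohydrin, racemic (6E,10E)-3-bromo-12-(1,4-dimethoxy-3-methylnaphthalen-2-yl)-2,6,10-trimethyldodeca-6,10-dien-2-ol | COc1c(C)c(C/C=C(\C)CC/C=C(\C)CCC(Br)C(C)(C)O)c(OC)c2ccccc12
F2 | step 4 | terminal epoxide, racemic 2-[(2E,6E)-9-(3,3-dimethyloxiran-2-yl)-3,7-dimethylnona-2,6-dien-1-yl]-1,4-dimethoxy-3-methylnaphthalene | COc1c(C)c(C/C=C(\C)CC/C=C(\C)CCC3OC3(C)C)c(OC)c2ccccc12
F3 | step 4 | trisnor aldehyde (4E,8E)-10-(1,4-dimethoxy-3-methylnaphthalen-2-yl)-4,8-dimethyldeca-4,8-dienal | COc1c(C)c(C/C=C(\C)CC/C=C(\C)CCC=O)c(OC)c2ccccc12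
F4 | step 4 | ethyl (2E,6E,10E)-12-(1,4-dimethoxy-3-methylnaphthalen-2-yl)-2,6,10-trimethyldodeca-2,6,10-trienoate | COc1c(C)c(C/C=C(\C)CC/C=C(\C)CC/C=C(\C)C(=O)OCC)c(OC)c2ccccc12
F5 | step 7 | silyl alkyne [(5E,9E,13E)-15-(1,4-dimethoxy-3-methylnaphthalen-2-yl)-5,9,13-trimethylpentadeca-5,9,13-trien-1-yn-1-yl]trimethylsilane | COc1c(C)c(C/C=C(\C)CC/C=C(\C)CC/C=C(\C)CCC#C[Si](C)(C)C)c(OC)c2ccccc12
F6 | step 7 | (E)-vinylsilane 2-[(2E,6E,10E,14E)-3,7,11-trimethyl-15-(trimethylsilyl)hexadeca-2,6,10,14-tetraen-1-yl]-1,4-dimethoxy-3-methylnaphthalene | COc1c(C)c(C/C=C(\C)CC/C=C(\C)CC/C=C(\C)CC/C=C(\C)[Si](C)(C)C)c(OC)c2ccccc12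
F7 | step 10 | homogeranylgeraniol (3E,7E,11E)-4,8,12,16-tetramethylheptadeca-3,7,11,15-tetraen-1-ol | CC(C)=CCC/C(C)=C/CC/C(C)=C/CC/C(C)=C/CCO
F8 | step 10 | homogeranylgeranyl iodide (6E,10E,14E)-17-iodo-2,6,10,14-tetramethylheptadeca-2,6,10,14-tetraene | CC(C)=CCC/C(C)=C/CC/C(C)=C/CC/C(C)=C/CCI
F9 | step 10 | homogeranylgeranylzinc bromide | CC(C)=CCC/C(C)=C/CC/C(C)=C/CC/C(C)=C/CC[Zn]Br
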